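**Retrosynthetic overview**

1. Ring E (C-5′ to C-10′) is disconnected last, at the ring bond C-5′–C-10′. This bond joins the isopropenyl-bearing C-5′ to the quaternary methyl/vinyl-bearing C-10′, so it is the central σ-bond of a hexa-1,5-diene (C-3′=C-4′–C-5′–C-10′–C-1′=C-2′). It can therefore be made by a palladium-catalysed reductive 3,3′-coupling of the two (E)-allylic carbonates of acyclic 29, with the 1,3-related C-7′ centre (which carries ring D) relaying both new stereocentres.
2. Ring D (dihydropyran: O, C-11, C-13, C-13′, C-11′, C-12′) comes from a hetero-Diels–Alder union of enal 28 with α-methylene lactone 19.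
3. Enal 28: the ring of (4S)-limonene oxide is cleaved between C-1 and C-2 (its stereocentre becomes C-7′), both carbonyls are olefinated to (E)-allyl units, and the same six carbons are reclosed as ring E in the key step.
4. Lactone 19 (rings A–C, cis-decalin): ring B is (S)-carvone, ring A comes from a methylenecyclohexane annulation (conjugate addition, then enolate alkylation), and ring C from iodolactonization after removal of the C-9 carbonyl.
5. Order of ring formation: B (bought), A, C, D, E.

Key step: step 20

Remark: the SMILES is read as a cis-fused decalin (CH3-14, H-5, the C-7–C-11 bond and the C-8–O bond all on one face, the 5-epimer of the isoalantolactone skeleton) joined to a (1R,2R,4S)-1-methyl-1-vinyl-2-isopropenylcyclohexane, antipodal to the common β-elemene series, which is why neither the natural lactone nor a natural elemane is used; eudesmane locants C-1 to C-15 are used for rings A (C-1–C-5, C-10), B (C-5–C-10) and C (lactone), primed elemane locants for ring E (C-5′–C-10′), and ring D is the dihydropyran.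

**Route**

Step 1
Reactants: 1 5-chloropent-1-yne
Product: 3 2-bromo-5-chloropent-1-ene, via alkenylborane 2 (not isolated)
Conditions: B-bromo-9-BBN, CH2Cl2, 0 °C; then AcOH, 0 → 20 °C
Reagents that add atoms: B-bromo-9-borabicyclo[3.3.1]nonane, BrB1C2CCCC1CCC2
Why: cis-bromoboration of the terminal alkyne places boron on C-1 and bromine on C-2, and protodeboronation of alkenylborane 2 by acetic acid with retention then gives the 2-bromoalk-1-ene (haloboration–protonolysis), the primary chloride being inert.

Step 2
Reactants: 4 (S)-(+)-carvone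
Product: 5 (5S)-5-(3-chloroprop-1-en-2-yl)-2-methylcyclohex-2-en-1-one
Conditions: Ca(OCl)2, solid CO2, CH2Cl2/H2O, 0 °C
Reagents that add atoms: calcium hypochlorite, [Ca+2].[O-]Cl.[O-]Cl
Why: hypochlorous acid generated in the two-phase mixture chlorinates the electron-rich isopropenyl group by an ene-type allylic chlorination with transposition of the double bond, whereas the conjugated ring alkene is deactivated and the C-5 stereocentre is not involved.

Step 3
Reactants: 5 (5S)-5-(3-chloroprop-1-en-2-yl)-2-methylcyclohex-2-en-1-one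
Product: 7 (5S)-5-(3-hydroxyprop-1-en-2-yl)-2-methylcyclohex-2-en-1-one, via acetate 6 (not isolated)
Conditions: KOAc, Bu4NI (cat.), DMF, 50 °C; then K2CO3 (cat.), MeOH, 0 °C
Reagents that add atoms: potassium acetate, CC(=O)[O-].[K+]
Why: SN2 displacement of the primary allylic chloride by acetate is followed by base-catalysed methanolysis (Zemplén-type transesterification) of acetate 6, conditions mild enough to leave the enone untouched.

Step 4
Reactants: 7 (5S)-5-(3-hydroxyprop-1-en-2-yl)-2-methylcyclohex-2-en-1-one
Product: 8 (5S)-5-[3-(tert-butyldimethylsilyloxy)prop-1-en-2-yl]-2-methylcyclohex-2-en-1-one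
Conditions: TBSCl, imidazole, DMF, 20 °C
Reagents that add atoms: tert-butyldimethylsilyl chloride, CC(C)(C)[Si](C)(C)Cl
Why: standard imidazole-promoted silylation of the primary allylic alcohol, needed so that the oxygen survives the organometallic, strong-base and palladium steps.

Step 5
Reactants: 8 (5S)-5-[3-(tert-butyldimethylsilyloxy)prop-1-en-2-yl]-2-methylcyclohex-2-en-1-one; 3 2-bromo-5-chloropent-1-ene
Product: 10 (2RS,3S,5S)-5-[3-(tert-butyldimethylsilyloxy)prop-1-en-2-yl]-3-(5-chloropent-1-en-2-yl)-2-methylcyclohexan-1-one, via Grignard reagent 9 (not isolated)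
Conditions: 3, Mg, THF, 35 °C; then CuBr·SMe2 (10 mol%), 8, THF, −78 → −30 °C; aq. NH4Cl
Reagents that add atoms: none
Why: copper-catalysed conjugate addition of alkenyl Grignard reagent 9 (formed by magnesium insertion into the C–Br bond, the alkyl chloride being much less reactive) occurs by axial attack anti to the C-5 substituent, which sets the new C-3 centre trans to it as is general for 5-substituted cyclohexenones, while C-2 is formed as an inconsequential epimer mixture.

Step 6
Reactants: 10 (2RS,3S,5S)-5-[3-(tert-butyldimethylsilyloxy)prop-1-en-2-yl]-3-(5-chloropent-1-en-2-yl)-2-methylcyclohexan-1-one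
Product: 11 12-(tert-butyldimethylsilyloxy)-5βH-eudesma-4(15),11(13)-dien-9-one
Conditions: t-BuOK, t-BuOH/THF, 20 °C
Reagents that add atoms: none
Why: intramolecular enolate C-alkylation (6-exo-tet, the second half of a methylenecyclohexane annulation) can proceed only from the more substituted C-2 enolate, and because the tether is anchored on the adjacent carbon the new bond forms on the tether face, so that the angular methyl (C-14) ends cis to H-5 and the quaternary centre C-10 is set by C-5 in a cis-decalin.

Step 7
Reactants: 11 12-(tert-butyldimethylsilyloxy)-5βH-eudesma-4(15),11(13)-dien-9-one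
Product: 13 12-(tert-butyldimethylsilyloxy)-5βH-eudesma-4(15),8,11(13)-trien-9-yl trifluoromethanesulfonate, via potassium enolate 12 (not isolated)
Conditions: KN(SiMe3)2, THF, −78 °C; then PhNTf2, −78 → 0 °C
Reagents that add atoms: N-phenylbis(trifluoromethanesulfonimide), O=S(=O)(N(c1ccccc1)S(=O)(=O)C(F)(F)F)C(F)(F)F
Why: C-10 is quaternary, so deprotonation can occur only at C-8 and the resulting enolate 12 is O-sulfonylated to the Δ8 enol triflate.

Step 8
Reactants: 13 12-(tert-butyldimethylsilyloxy)-5βH-eudesma-4(15),8,11(13)-trien-9-yl trifluoromethanesulfonate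
Product: 14 12-(tert-butyldimethylsilyloxy)-5βH-eudesma-4(15),8,11(13)-triene
Conditions: Pd(OAc)2 (5 mol%), PPh3 (10 mol%), Bu3N, HCO2H, DMF, 60 °C
Reagents that add atoms: none
Why: palladium-catalysed formate reduction of an enol triflate (oxidative addition to zerovalent palladium, exchange to the formate, decarboxylation to a palladium hydride, reductive elimination) removes the C-9 oxygen and leaves the C-8/C-9 alkene needed for lactonization, without affecting the silyl ether or the other alkenes.

Step 9
Reactants: 14 12-(tert-butyldimethylsilyloxy)-5βH-eudesma-4(15),8,11(13)-triene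
Product: 15 5βH-eudesma-4(15),8,11(13)-trien-12-ol
Conditions: Bu4NF, THF, 0 → 20 °C
Reagents that add atoms: none
Why: fluoride-induced cleavage of the silyl ether liberates the primary allylic alcohol.

Step 10
Reactants: 15 5βH-eudesma-4(15),8,11(13)-trien-12-ol
Product: 17 5βH-eudesma-4(15),8,11(13)-trien-12-oic acid, via enal 16 (not isolated)
Conditions: MnO2, CH2Cl2, 20 °C; filter; then NaClO2, NaH2PO4, 2-methylbut-2-ene, t-BuOH/H2O, 0 °C
Reagents that add atoms: sodium chlorite, [Na+].[O-]Cl=O
Why: MnO2 oxidises only the allylic alcohol to enal 16 under neutral conditions and the Pinnick oxidation then converts the aldehyde into the acrylic acid, with 2-methylbut-2-ene scavenging hypochlorous acid so that the three other alkenes and the doubly allylic C-7 hydrogen are spared.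

Step 11
Reactants: 17 5βH-eudesma-4(15),8,11(13)-trien-12-oic acid
Product: 18 9α-iodo-5βH-eudesma-4(15),11(13)-dien-12,8β-olide
Conditions: I2, NaHCO3, MeCN, 0 °C, dark
Reagents that add atoms: iodine, [I][I]
Why: kinetic iodolactonization, in which reversible iodonium formation is productive only at the C-8/C-9 alkene because the carboxylate on the β-oriented C-7 side chain can open it 5-exo at C-8 anti to iodine, so that the new C-8–O bond is necessarily cis to the C-7–C-11 bond (cis-fused γ-lactone, 8β-O, 9α-I).

Step 12
Reactants: 18 9α-iodo-5βH-eudesma-4(15),11(13)-dien-12,8β-olide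
Product: 19 5βH-eudesma-4(15),11(13)-dien-12,8β-olide (5-epi-isoalantolactone)
Conditions: Bu3SnH (1.1 equiv), Et3B (cat.), air, toluene, 0 °C
Reagents that add atoms: none
Why: radical chain reduction of the secondary iodide by Bu3SnH at low temperature, where iodine abstraction is much faster than stannyl-radical addition to the acrylate and the C-9 radical has no favourable cyclization mode (only 4-exo or 5-endo), so it is simply reduced.

Step 13
Reactants: 20 (4S)-limonene 1,2-oxide (cis/trans mixture)
Product: 22 (3S)-6-oxo-3-(prop-1-en-2-yl)heptanal, via diol 21 (not isolated)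
Conditions: H5IO6, THF/H2O, 0 → 20 °C
Reagents that add atoms: water, O
Why: aqueous periodic acid hydrolyses either epoxide diastereomer to diol 21 and cleaves the glycol (Malaprade reaction), which opens the ring between C-1 and C-2 and leaves the remote stereocentre untouched as C-3 of the keto aldehyde.

Step 14
Reactants: 22 (3S)-6-oxo-3-(prop-1-en-2-yl)heptanal
Product: 23 ethyl (2E,5S)-2-methyl-8-oxo-5-(prop-1-en-2-yl)non-2-enoate
Conditions: Ph3P=C(CH3)CO2Et, CH2Cl2, 20 °C
Reagents that add atoms: ethyl 2-(triphenylphosphoranylidene)propanoate, CCOC(=O)C(C)=P(c1ccccc1)(c1ccccc1)c1ccccc1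
Why: the stabilised, α-branched ylide reacts only with the aldehyde and gives the (E)-trisubstituted enoate (Wittig reaction under thermodynamic control of the oxaphosphetane).

Step 15
Reactants: 23 ethyl (2E,5S)-2-methyl-8-oxo-5-(prop-1-en-2-yl)non-2-enoate
Product: 24 diethyl (2E,5S,8E)-2,8-dimethyl-5-(prop-1-en-2-yl)deca-2,8-dienedioate
Conditions: (EtO)2P(O)CH2CO2Et, NaH, THF, 0 → 65 °C; chromatographic removal of the 8Z isomer
Reagents that add atoms: triethyl phosphonoacetate, CCOC(=O)CP(=O)(OCC)OCC
Why: Horner–Wadsworth–Emmons olefination of the methyl ketone is expected to favour the E isomer (ester trans to the longer chain), and the minor 8Z isomer is removed by chromatography so that both allyl units have defined geometry.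

Step 16
Reactants: 24 diethyl (2E,5S,8E)-2,8-dimethyl-5-(prop-1-en-2-yl)deca-2,8-dienedioate
Product: 25 (2E,5S,8E)-2,8-dimethyl-5-(prop-1-en-2-yl)deca-2,8-diene-1,10-diol
Conditions: i-Bu2AlH, CH2Cl2, −78 °C; aq. potassium sodium tartrate work-up
Reagents that add atoms: none
Why: i-Bu2AlH reduces both conjugated esters by 1,2-addition to the allylic alcohols without touching the alkenes.

Step 17
Reactants: 25 (2E,5S,8E)-2,8-dimethyl-5-(prop-1-en-2-yl)deca-2,8-diene-1,10-diol
Product: 26 (2E,5S,8E)-2,8-dimethyl-5-(prop-1-en-2-yl)deca-2,8-diene-1,10-diyl bis(methyl carbonate)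
Conditions: ClCO2Me, pyridine, DMAP (cat.), CH2Cl2, 0 °C
Reagents that add atoms: methyl chloroformate, COC(=O)Cl
Why: acylation of both primary allylic alcohols gives the carbonates that later serve as leaving groups and as internal source of methoxide for the palladium chemistry.

Step 18
Reactants: 26 (2E,5S,8E)-2,8-dimethyl-5-(prop-1-en-2-yl)deca-2,8-diene-1,10-diyl bis(methyl carbonate)
Product: 28 (2E,5S,8E)-2,8-dimethyl-5-(3-oxoprop-1-en-2-yl)deca-2,8-diene-1,10-diyl bis(methyl carbonate), via allylic alcohol 27 (not isolated)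
Conditions: SeO2 (cat.), t-BuOOH, salicylic acid (cat.), CH2Cl2, 20 °C; then MnO2, CH2Cl2, 20 °C
Reagents that add atoms: selenium dioxide, O=[Se]=O; tert-butyl hydroperoxide, CC(C)(C)OO
Why: Riley oxidation (ene reaction of SeO2 followed by 2,3-sigmatropic shift) should take place at the isopropenyl methyl because the two trisubstituted alkenes are deactivated by their allylic carbonate oxygens, as in the known selective oxidation of the remote alkene of geranyl esters, and MnO2 then oxidises allylic alcohol 27 to the enal.

Step 19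
Reactants: 19 5βH-eudesma-4(15),11(13)-dien-12,8β-olide; 28 (2E,5S,8E)-2,8-dimethyl-5-(3-oxoprop-1-en-2-yl)deca-2,8-diene-1,10-diyl bis(methyl carbonate)
Product: 29 spiro adduct: 5βH-eudesm-4(15)-en-12,8β-olide spiro-linked at C-11 to C-2 of a 3,4-dihydro-2H-pyran whose C-5 carries the (2E,5S,8E)-1,10-bis(methoxycarbonyloxy)-2,8-dimethyldeca-2,8-dien-5-yl group (pyran oxygen on the lactone face of H-7 and H-8)
Conditions: neat (1.5 equiv of 28), BHT (cat.), 90 °C, sealed tube, argon
Reagents that add atoms: none
Why: thermal hetero-Diels–Alder reaction of the acrolein-dimer type in which the s-cis enal 28 is the 1-oxadiene and the strained exocyclic alkene of 19 the dienophile, where leading C-13–C-13′ bond formation directs oxygen to the substituted carbon C-11 and attack on the convex lactone face (anti to C-6 and C-9 of ring B, syn to H-7 and H-8) sets the spiro centre, the 4(15)-alkene and the carbonate-bearing trisubstituted alkenes being far poorer dienophiles.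

Step 20
Reactants: 29 spiro adduct
Product: 31 target CNP0353330.1, via allylboronate 30 (not isolated)
Conditions: Pd2(dba)3 (5 mol%), 1,2-bis(diphenylphosphino)benzene (12 mol%), B2pin2 (1.05 equiv, syringe pump), THF (5 mM), 60 °C
Reagents that add atoms: none
Why: Proposed new method: zerovalent palladium ionises one allylic carbonate (CO2 and methoxide are released), methoxide-assisted transmetalation with B2pin2 and C–B reductive elimination give allylboronate 30 (Miyaura-type allylic borylation), and the second π-allylpalladium methoxide then transmetalates with this tethered boronate to an eleven-membered bis(η1-allyl)palladacycle that closes ring E by inner-sphere 3,3′-reductive elimination between C-5′ and C-10′; the closest known reactions are the palladium-catalysed branch-selective allyl–allyl cross-coupling of allylboronates with allylic carbonates, which forms vicinal tertiary and quaternary centres, and the intramolecular palladium-catalysed coupling of allylstannanes with allylic carboxylates to 1,2-divinylcycloalkanes. Ring E is closed in the 6-exo sense at both allyl termini, the two (E)-allyl units and the palladium forming a chair-like seven-membered array fused to the nascent cyclohexane chair (the metalla-analogue of the germacrene-to-elemene Cope transition state). C-10′ and C-5′ are both set in this event by the existing C-7′ centre, whose dihydropyranyl substituent sits equatorial on the forming chair, while the E geometry of both alkenes places vinyl and isopropenyl trans-diequatorial and CH3-14′ axial. The step needs 3,3′- over 1,1′- or 1,3′-selectivity, which the small-bite-angle diphosphine and the six- versus ten- or eight-membered ring size should secure, and any head-to-head ten-membered diene would in any case converge on 31 by Cope rearrangement; it also needs intramolecular over intermolecular coupling, secured by high dilution and slow addition of the diboron reagent. The enol ether, the lactone and the 1,1-disubstituted alkenes are inert to these neutral conditions.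

**Compound list**

1 | 5-chloropent-1-yne | C#CCCCCl | starting material
2 | (Z)-9-(2-bromo-5-chloropent-1-en-1-yl)-9-borabicyclo[3.3.1]nonane | Br/C(CCCCl)=C\B1C2CCCC1CCC2 | intermediate
3 | 2-bromo-5-chloropent-1-ene | C=C(Br)CCCCl | intermediate
4 | (S)-(+)-carvone, (5S)-2-methyl-5-(prop-1-en-2-yl)cyclohex-2-en-1-one | CC1=CC[C@@H](CC1=O)C(C)=C | starting material
5 | (5S)-5-(3-chloroprop-1-en-2-yl)-2-methylcyclohex-2-en-1-one | CC1=CC[C@@H](CC1=O)C(=C)CCl | intermediate
6 | (5S)-5-(3-acetoxyprop-1-en-2-yl)-2-methylcyclohex-2-en-1-one | CC1=CC[C@@H](CC1=O)C(=C)COC(C)=O | intermediate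
7 | (5S)-5-(3-hydroxyprop-1-en-2-yl)-2-methylcyclohex-2-en-1-one | CC1=CC[C@@H](CC1=O)C(=C)CO | intermediate
8 | (5S)-5-[3-(tert-butyldimethylsilyloxy)prop-1-en-2-yl]-2-methylcyclohex-2-en-1-one | CC1=CC[C@@H](CC1=O)C(=C)CO[Si](C)(C)C(C)(C)C | intermediate
9 | (5-chloropent-1-en-2-yl)magnesium bromide | C=C([Mg]Br)CCCCl | intermediate
10 | (2RS,3S,5S)-5-[3-(tert-butyldimethylsilyloxy)prop-1-en-2-yl]-3-(5-chloropent-1-en-2-yl)-2-methylcyclohexan-1-one (3,5-trans; C-2 epimer mixture) | CC1C(=O)C[C@@H](C(=C)CO[Si](C)(C)C(C)(C)C)C[C@@H]1C(=C)CCCCl | intermediate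
11 | 12-(tert-butyldimethylsilyloxy)-5βH-eudesma-4(15),11(13)-dien-9-one; (3S,4aR,8aS)-3-[3-(tert-butyldimethylsilyloxy)prop-1-en-2-yl]-8a-methyl-5-methylideneoctahydronaphthalen-1(2H)-one; cis-decalin with CH3-14, H-5 and the C-7 side chain on one face | O=C1C[C@@H](C(=C)CO[Si](C)(C)C(C)(C)C)C[C@@H]2C(=C)CCC[C@]12C | intermediate
12 | potassium 8-en-9-olate of 11 | [K+].[O-]C1=C[C@@H](C(=C)CO[Si](C)(C)C(C)(C)C)C[C@@H]2C(=C)CCC[C@]12C | intermediate
13 | 12-(tert-butyldimethylsilyloxy)-5βH-eudesma-4(15),8,11(13)-trien-9-yl trifluoromethanesulfonate | O=S(=O)(OC1=C[C@@H](C(=C)CO[Si](C)(C)C(C)(C)C)C[C@@H]2C(=C)CCC[C@]12C)C(F)(F)F | intermediate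
14 | 12-(tert-butyldimethylsilyloxy)-5βH-eudesma-4(15),8,11(13)-triene | C1=C[C@@H](C(=C)CO[Si](C)(C)C(C)(C)C)C[C@@H]2C(=C)CCC[C@]12C | intermediate
15 | 5βH-eudesma-4(15),8,11(13)-trien-12-ol | C1=C[C@@H](C(=C)CO)C[C@@H]2C(=C)CCC[C@]12C | intermediate
16 | 5βH-eudesma-4(15),8,11(13)-trien-12-al | C1=C[C@@H](C(=C)C=O)C[C@@H]2C(=C)CCC[C@]12C | intermediate
17 | 5βH-eudesma-4(15),8,11(13)-trien-12-oic acid | C1=C[C@@H](C(=C)C(=O)O)C[C@@H]2C(=C)CCC[C@]12C | intermediate
18 | 9α-iodo-5βH-eudesma-4(15),11(13)-dien-12,8β-olide | C=C1C(=O)O[C@@H]2[C@@H](I)[C@@]3(C)CCCC(=C)[C@H]3C[C@H]12 | intermediate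
19 | 5βH-eudesma-4(15),11(13)-dien-12,8β-olide (5-epi-isoalantolactone); (3aR,4aR,8aR,9aR)-8a-methyl-3,5-dimethylidenedecahydronaphtho[2,3-b]furan-2(3H)-one | C=C1C(=O)O[C@@H]2C[C@@]3(C)CCCC(=C)[C@H]3C[C@H]12 | intermediate
20 | (4S)-limonene 1,2-oxide (cis/trans mixture at the epoxide) | C=C(C)[C@H]1CCC2(C)OC2C1 | starting material
21 | (4S)-p-menth-8-ene-1,2-diol | C=C(C)[C@H]1CCC(C)(O)C(O)C1 | intermediate
22 | (3S)-6-oxo-3-(prop-1-en-2-yl)heptanal | CC(=O)CC[C@@H](CC=O)C(C)=C | intermediate
23 | ethyl (2E,5S)-2-methyl-8-oxo-5-(prop-1-en-2-yl)non-2-enoate | CCOC(=O)/C(C)=C/C[C@H](CCC(C)=O)C(C)=C | intermediate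
24 | diethyl (2E,5S,8E)-2,8-dimethyl-5-(prop-1-en-2-yl)deca-2,8-dienedioate | CCOC(=O)/C(C)=C/C[C@H](CC/C(C)=C/C(=O)OCC)C(C)=C | intermediate
25 | (2E,5S,8E)-2,8-dimethyl-5-(prop-1-en-2-yl)deca-2,8-diene-1,10-diol | OC/C(C)=C/C[C@H](CC/C(C)=C/CO)C(C)=C | intermediate
26 | (2E,5S,8E)-2,8-dimethyl-5-(prop-1-en-2-yl)deca-2,8-diene-1,10-diyl bis(methyl carbonate) | COC(=O)OC/C(C)=C/C[C@H](CC/C(C)=C/COC(=O)OC)C(C)=C | intermediate
27 | (2E,5S,8E)-5-(3-hydroxyprop-1-en-2-yl)-2,8-dimethyldeca-2,8-diene-1,10-diyl bis(methyl carbonate) | COC(=O)OC/C(C)=C/C[C@H](CC/C(C)=C/COC(=O)OC)C(=C)CO | intermediate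
28 | (2E,5S,8E)-2,8-dimethyl-5-(3-oxoprop-1-en-2-yl)deca-2,8-diene-1,10-diyl bis(methyl carbonate) | COC(=O)OC/C(C)=C/C[C@H](CC/C(C)=C/COC(=O)OC)C(=C)C=O | intermediate
29 | spiro adduct of 19 and 28 (rings A–D; acyclic bis(allylic carbonate) chain on pyran C-5, chain centre S) | COC(=O)OC/C(C)=C/C[C@H](CC/C(C)=C/COC(=O)OC)C1=CO[C@@]2(CC1)C(=O)O[C@@H]1C[C@@]3(C)CCCC(=C)[C@H]3C[C@@H]12 | intermediate
30 | mono(allylboronate) of 29 (one carbonate replaced by pinacolboryl; either terminus, one regioisomer drawn) | COC(=O)OC/C(C)=C/C[C@H](CC/C(C)=C/CB1OC(C)(C)C(C)(C)O1)C1=CO[C@@]2(CC1)C(=O)O[C@@H]1C[C@@]3(C)CCCC(=C)[C@H]3C[C@@H]12 | intermediate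
31 | CNP0353330.1: spiro adduct carrying on pyran C-5 the (1S,3R,4R)-4-ethenyl-4-methyl-3-(prop-1-en-2-yl)cyclohexyl group | C=C[C@@]1(C)CC[C@H](C2=CO[C@@]3(CC2)C(=O)O[C@@H]2C[C@@]4(C)CCCC(=C)[C@H]4C[C@@H]23)C[C@@H]1C(=C)C | target

**Step count and risks**

Total step count: 20. Longest linear sequence: 13 steps (from 4 through steps 2–12, 19 and 20 to 31).

Steps most likely to fail:

1. Step 20 (proposed new method). The π-allylpalladium intermediates may undergo β-hydride elimination to 1,3-dienes, both termini may be borylated without C–C coupling, coupling may turn intermolecular, or the reductive elimination may lose regio- or diastereocontrol. The fallback sets out from 29 and comes back at 31 with known chemistry. K2CO3 in MeOH at 0 °C would cleave both methyl carbonates to the diol F1. CBr4/PPh3 with 2,6-lutidine in CH2Cl2 at −20 °C would convert it into the bis(allylic bromide) F2. Slow addition of F2 to Ni(cod)2 in DMF at high dilution (intramolecular coupling of an α,ω-bis(allylic bromide) mediated by zerovalent nickel) should give 31 directly by tail-to-tail coupling and/or the head-to-head cyclodeca-1,5-diene F3. Heating F3 in toluene at about 110 °C should convert it into 31 by Cope rearrangement through the chair–chair transition state with the C-7′ substituent equatorial.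

2. Step 18. The ene oxidation may show poor site selectivity, attacking the allylic methyl or methylene groups of the two trisubstituted alkenes, or may over-oxidise. The fallback sets out from 24 and comes back at 27. With both trisubstituted alkenes still present as unreactive enoates, SeO2 (cat.)/t-BuOOH in CH2Cl2 should hydroxylate only the isopropenyl methyl to give the hydroxy diester F4. TBSCl/imidazole would give the silyl ether F5, i-Bu2AlH at −78 °C the silyloxy diol F6, and ClCO2Me/pyridine the silyloxy biscarbonate F7. HF·pyridine in THF would then release 27, which MnO2 converts into 28 as in the main route.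

3. Step 12. Stannyl radicals or the C-9 radical may add to the α-methylene lactone (hydrostannation, oligomerisation) in competition with iodine abstraction and hydrogen transfer. The fallback sets out from 15 and comes back at 19, removing iodine before the acrylate exists. I2/NaHCO3 in MeCN at 0 °C would effect iodoetherification of 15 (5-exo, same cis selectivity) to the iodo ether F8. Bu3SnH/Et3B would reduce it to the cyclic allylic ether F9. CrO3·2C5H5N in CH2Cl2 (Collins oxidation of the allylic, α-oxygenated C-12 methylene) would then give lactone 19.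

Further compounds
F1 | step 20 | diol corresponding to 29 (both carbonates replaced by OH) | OC/C(C)=C/C[C@H](CC/C(C)=C/CO)C1=CO[C@@]2(CC1)C(=O)O[C@@H]1C[C@@]3(C)CCCC(=C)[C@H]3C[C@@H]12
F2 | step 20 | bis(allylic bromide) corresponding to 29 | BrC/C(C)=C/C[C@H](CC/C(C)=C/CBr)C1=CO[C@@]2(CC1)C(=O)O[C@@H]1C[C@@]3(C)CCCC(=C)[C@H]3C[C@@H]12
F3 | step 20 | head-to-head isomer of 31 with an (E,E)-1,5-dimethylcyclodeca-1,5-dien-8-yl (germacradienyl) ring on pyran C-5 | C/C1=C\C[C@@H](C2=CO[C@@]3(CC2)C(=O)O[C@@H]2C[C@@]4(C)CCCC(=C)[C@H]4C[C@@H]23)CC/C(C)=C/CC1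
F4 | step 18 | diethyl (2E,5S,8E)-5-(3-hydroxyprop-1-en-2-yl)-2,8-dimethyldeca-2,8-dienedioate | CCOC(=O)/C(C)=C/C[C@H](CC/C(C)=C/C(=O)OCC)C(=C)CO
F5 | step 18 | diethyl (2E,5S,8E)-5-[3-(tert-butyldimethylsilyloxy)prop-1-en-2-yl]-2,8-dimethyldeca-2,8-dienedioate | CCOC(=O)/C(C)=C/C[C@H](CC/C(C)=C/C(=O)OCC)C(=C)CO[Si](C)(C)C(C)(C)C
F6 | step 18 | (2E,5S,8E)-5-[3-(tert-butyldimethylsilyloxy)prop-1-en-2-yl]-2,8-dimethyldeca-2,8-diene-1,10-diol | OC/C(C)=C/C[C@H](CC/C(C)=C/CO)C(=C)CO[Si](C)(C)C(C)(C)C
F7 | step 18 | (2E,5S,8E)-5-[3-(tert-butyldimethylsilyloxy)prop-1-en-2-yl]-2,8-dimethyldeca-2,8-diene-1,10-diyl bis(methyl carbonate) | COC(=O)OC/C(C)=C/C[C@H](CC/C(C)=C/COC(=O)OC)C(=C)CO[Si](C)(C)C(C)(C)C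
F8 | step 12 | 9α-iodo-8β,12-epoxy-5βH-eudesma-4(15),11(13)-diene | C=C1CO[C@@H]2[C@@H](I)[C@@]3(C)CCCC(=C)[C@H]3C[C@H]12
F9 | step 12 | 8β,12-epoxy-5βH-eudesma-4(15),11(13)-diene | C=C1CO[C@@H]2C[C@@]3(C)CCCC(=C)[C@H]3C[C@H]12
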